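## The problem

The target is an angular profisetinidin tetramer: a (+)-catechin hub, (2R,3S), carries one fisetinidol unit on C8 of its ring A (unit 4) and a second on C6 (unit 2), and unit 2 carries a third (unit 1) on its own C6. Each of the three interflavan bonds runs from an sp3 C4, on the α face, to an aromatic carbon ortho to oxygen, so three aryl–C4 bonds must be made at three defined positions; coupling of flavan-4-yl cations cannot do this reliably, because it does not tell C6 from C8 of a resorcinol-type ring, nor ring A of unit 2 from ring A of unit 4. Of the eleven stereocentres, C2 and C3 of the hub come with catechin, and each fisetinidol unit adds an all-trans C2/C3/C4 triad. Inside a unit C4 can direct C3 and C2 through the pyran ring, but the units are too far apart for one to direct the next, so every C4 needs reagent control. Thirteen phenolic hydroxyls oxidise and chelate and must stay masked to the end; the electron-rich rings are open to electrophiles and oxidants, and aryl–C4 bonds to the phloroglucinol-type hub ring do not survive strong acid. The feature that opens the route is that the pyran of each fisetinidol unit has a single heteroatom, O1, bonded to aromatic C8a and to C2. With O1 taken out, C8a–C2 closes a five-membered ring, a 6-oxygenated 3-arylindan-1-one whose carbonyl carbon is the future C2 and whose only stereocentre is the future C4. That centre is β to the ketone, so conjugate addition can set it, and a peracid returns O1 on the aryl side.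

## Retrosynthesis

**45 to 44.** The last operation only unveils the polyphenol: the fourteen O–benzyl bonds of 44 are cut. Benzyl ethers stand up to bases, organometallic reagents, peracid and boranes, and hydrogenolysis is neutral, so the interflavan bonds are not put at risk as they would be by acid-labile masking. The three secondary hydroxyls of the fisetinidol units are left free in 44, because nothing after their creation needs them masked.

**Unit 1: 44 back to 34.** Unit 1 ends the chain and is cut first. C3–O and C2–H are cut together, giving flav-2-ene 42. C2–C1' is cut to lactone 40 and arylmagnesium bromide 17. O1 is deleted from 40 to give indanone 39. The C3–C3a bond of 39 (C4–C4a of the unit) is cut to boronate 38, made from bromide 37, and the enone C=C of 37 is cut to aldehyde 36 and bromoacetophenone 9. Against a cation coupling onto the trimer, this fixes the site: the aldehyde carbon of 36 becomes C4 of unit 1. Aldehyde 36 comes from alkene 35 and that from chloride 34. The chlorine is placed on C6 of unit 2 by the acetophenone used for that unit. Chloride is preferred to bromide because it is inert to palladium borylation, rhodium, peracid, the arylmagnesium reagent and borane. The forward steps must tolerate two free secondary alcohols.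

**Unit 2: 34 back to 21.** The same five cuts lead through 32, 30 (with 17), 29, 28 and 27 to aldehyde 23 and bromochloroacetophenone 26. Aldehyde 23 comes from bromide 21 by exchange of bromine for a formyl group. This removes a whole flavan unit and leaves a dimer whose only reactive site is the C6 bromide. The forward condensation must work on an aldehyde flanked by two benzyloxy groups.

**Unit 4, C2 and C3: 21 to 19.** C3–O and C2–H are cut across the enol ether of 19. Both remaining stereocentres then arise in one syn addition controlled by C4. The neighbouring cut, C3–O alone by enolate hydroxylation followed by hemiketal reduction for C2, needs more steps and a protecting group. The forward reaction must add to the face away from the C4 aryl group.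

**Unit 4, ring B: 19 to 14 and 17.** C2–C1' is cut, so the lactone carbonyl of 14 is the C2 electrophile for the aryl group of 17, and loss of water gives the enol ether. This brings in ring B as a simple arylmetal reagent. Magnesium is chosen as the metal because an aryl Grignard reagent adds to the lactone but does not exchange with the aryl bromide on hub C6, and because its THF solution keeps, so that one reagent serves all three units. The addition must stop after one equivalent.

**Unit 4, key cut: 14 to 13.** O1 is deleted, that is O1–C8a and O1–C2 are cut, and the ring contracts to the 3-arylindan-1-one 13. The alternatives are to close the pyran by C–O bond formation onto an open chain or to add a phenol-bearing aryl group to a cinnamate; both need a free or masked ortho-phenol on a metalated arene. The indanone needs only a ketone. Forward, the aryl carbon and not the methylene must migrate, and the peracid must spare the electron-rich rings. The hub in 13 is fully substituted because C6 carries bromine, which is also the handle for unit 2.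

**Indanone: 13 back to 6 and 9.** The C6–Br bond of 13 is cut to 12. The C3–C3a bond of 12 is cut to boronate 11, which comes from bromide 10. The enone of 10 is cut to hub aldehyde 6 and bromoacetophenone 9. The stereocentre is set in the ring-forming conjugate addition by a chiral rhodium catalyst. Bromination is placed after ring formation because the indanone ring is then deactivated and only hub C6 reacts.

**Starting materials.** Aldehyde 6 comes from bromide 4 (via 5), which comes from ethers 3 and 2 and (+)-catechin 1. Ketone 9 comes from 8 and 3'-hydroxyacetophenone 7. Ketone 26 comes from 25 and 4'-chloro-3'-hydroxyacetophenone 24. Grignard reagent 17 comes from bromide 16 and that from 4-bromocatechol 15. Each is one or two routine steps from a purchasable compound, and catechin supplies ring A, C2 and C3 of the hub unchanged.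

## Roads not taken

**Alternative 1:** The hub benzene ring is cut through C4a–C8a, C5–C6 and C7–C8, so that it and the hub pyran would arise from three carbon–carbon triple bonds. Two of them are already linked by the O1–C2–C3–C4 chain and carry unit 4; the third carries units 1 and 2. The forward step is a [2+2+2] cyclotrimerisation with [Rh(cod)2]BF4 and BINAP (cationic monovalent rhodium) to the tetramer A1, which has triisopropylsilyl ethers on hub O5 and O7.
- Merits: two large halves are joined in the ring-forming step, and every oxygen of the hub ring is placed by construction.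
- Weak points: the hub ring, C2 and C3 are rebuilt although catechin supplies them. All three alkynes are oxygen-substituted and sensitive. The untethered alkyne can insert in two orientations. A hexasubstituted benzene must form between alkyne carbons that each bear a bulky diarylmethine stereocentre. The three fisetinidol units and their nine stereocentres still have to be made by other means.
- Comparison: this road is more convergent and would have a shorter longest linear sequence. The chosen plan sets against that the intact chiral-pool hub, regiochemistry that never depends on the orientation of an untethered partner, and the absence of ynol ethers.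

**Alternative 2:** The three C4–C4a bonds are cut, leading back to three aryl alkynes, each with a tethered aryl propargyl ether; the aryl–alkyne bonds come from cross-coupling. The forward step is a triple 6-endo hydroarylation with Ph3PAuNTf2 (cationic monovalent gold) to the tris(flav-3-ene) A2.
- Merits: three pyran rings close in one catalytic operation, and the interflavan positions are as secure as in the chosen plan.
- Weak points: C4 ends as an sp2 carbon. All three C4 centres and all three C3 hydroxyls must then come from three additions on one molecule, each controlled only by C2. C2 of a 2-aryl-2H-chromene can lose its configuration by reversible electrocyclic ring opening. Three enantiopure propargylic aryl ethers are needed. The hub ring must cyclise at a fully substituted position.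
- Comparison: on paper this road is shorter. The chosen plan answers by setting C4 first under catalyst control and letting the robust C4 centre direct C2 and C3, so no labile centre is carried.

**Alternative 3:** Ring A of unit 2 is cut at C8a–C8, C6–C7 and C8a–C4a. It would be built around unit 1 by irradiating a diazo ketone precursor to a vinylketene, which adds (triisopropylsiloxy)acetylene A4. Opening of the cyclobutenone and six-electron closure give the resorcinol monosilyl ether A3, with unit 1 on C6.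
- Merits: the unit 1–unit 2 junction is regiochemically unambiguous, and the two ring oxygens come out differentiated, the free phenol for O1 and the silyl ether for O7.
- Weak points: only one of three junctions is solved. Unit 1 must already exist with its C4 attached to the unsaturated carbonyl system, where it can epimerise. The substrate contains several benzyloxyarene chromophores that absorb the same light. The pyran of unit 2, its bond to the hub and unit 4 still need another method.
- Comparison: for this one bond the road is better than carrying a chlorine handle and converting it in two steps. The chosen plan offers one repeated module for all three junctions.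

Key step: step 11

Assumption: 4'-chloro-3'-hydroxyacetophenone (24) is taken as a purchasable building block.
Assumption: the sense of induction of (S)-MonoPhos in the rhodium cyclisations is taken from the usual model for this ligand; if indanone 12 shows the opposite configuration at C3, the antipodal ligand is used in steps 9, 21 and 29.
Assumption: Grignard reagent 17 is kept as a titrated THF stock solution under argon and drawn on in steps 14, 23 and 31.

Shorthand in names:
- hub = 3,5,7,3',4'-penta-O-benzyl-(+)-catechin, (2R,3S), with positions 6 and 8 on ring A.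
- Fis = 7,3',4'-tri-O-benzylfisetinidol unit, (2R,3S), 3-OH free, bonded through C4 on its α face (3,4-trans).
- dimer = Fis-(4α→8)-hub.
- trimer = Fis-(4α→6)-[Fis-(4α→8)]-hub.
- C6 of unit 2 = the ring A carbon of the Fis unit on hub C6 that is para to O1 and ortho to the 7-benzyloxy group.

## Route

Step 1
Reactants: 1 (+)-catechin
Product: 2 5,7,3',4'-tetra-O-benzyl-(+)-catechin
Conditions: BnBr, K2CO3, DMF, 0 °C to rt
Reagents that add atoms: benzyl bromide, BrCc1ccccc1
Why: Williamson etherification of the four phenols with carbonate as base; the secondary alcohol is not deprotonated and C2 is not epimerised under these mild conditions.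

Step 2
Reactants: 2 5,7,3',4'-tetra-O-benzyl-(+)-catechin
Product: 3 3,5,7,3',4'-penta-O-benzyl-(+)-catechin (hub)
Conditions: NaH, BnBr, DMF, 0 °C to rt
Reagents that add atoms: benzyl bromide, BrCc1ccccc1
Why: Williamson etherification of the remaining secondary hydroxyl through its sodium alkoxide; no stereocentre is touched.

Step 3
Reactants: 3 hub
Product: 4 8-bromo-hub
Conditions: NBS, CH2Cl2, −78 °C to 0 °C
Reagents that add atoms: N-bromosuccinimide, O=C1CCC(=O)N1Br
Why: Electrophilic aromatic bromination; in 5,7-dibenzyloxyflavans C8 reacts before C6, and one equivalent at low temperature should stop at the monobromide.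

Step 4
Reactants: 4 8-bromo-hub
Product: 6 hub-8-carbaldehyde, via 8-lithio-hub 5 (not isolated)
Conditions: n-BuLi, THF, −78 °C; DMF; H2O
Reagents that add atoms: N,N-dimethylformamide, CN(C)C=O
Why: Bromine–lithium exchange is faster than attack on benzyl ethers at −78 °C, and the aryllithium is formylated by DMF (hemiaminal collapse on work-up).

Step 5
Reactants: 7 3'-hydroxyacetophenone
Product: 8 3'-(benzyloxy)acetophenone
Conditions: BnBr, K2CO3, acetone, reflux
Reagents that add atoms: benzyl bromide, BrCc1ccccc1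
Why: Williamson etherification of the phenol.

Step 6
Reactants: 8 3'-(benzyloxy)acetophenone
Product: 9 1-[5-(benzyloxy)-2-bromophenyl]ethanone
Conditions: NBS, MeCN, rt
Reagents that add atoms: N-bromosuccinimide, O=C1CCC(=O)N1Br
Why: Electrophilic aromatic bromination para to the benzyloxy group, which is the position ortho to the acetyl group; without acid or radical initiation the methyl ketone is not brominated.

Step 7
Reactants: 6 hub-8-carbaldehyde; 9 1-[5-(benzyloxy)-2-bromophenyl]ethanone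
Product: 10 (E)-1-[5-(benzyloxy)-2-bromophenyl]-3-(hub-8-yl)prop-2-en-1-one
Conditions: KOH, EtOH/THF, rt
Reagents that add atoms: none
Why: Claisen–Schmidt condensation; the aldehyde has no α-hydrogen, the methyl ketone is the only enolisable partner, and dehydration gives the E-enone.

Step 8
Reactants: 10 bromochalcone
Product: 11 (E)-1-[5-(benzyloxy)-2-(4,4,5,5-tetramethyl-1,3,2-dioxaborolan-2-yl)phenyl]-3-(hub-8-yl)prop-2-en-1-one
Conditions: B2pin2, Pd(dppf)Cl2, KOAc, dioxane, 80 °C
Reagents that add atoms: bis(pinacolato)diboron, CC1(C)OB(OC1(C)C)B1OC(C)(C)C(C)(C)O1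
Why: Miyaura borylation of the aryl bromide activated by the ortho carbonyl group; acetate as base leaves the enone and the benzyl ethers alone.

Step 9
Reactants: 11 boronate chalcone
Product: 12 (3S)-6-(benzyloxy)-3-(hub-8-yl)indan-1-one
Conditions: [RhCl(C2H4)2]2, (S)-MonoPhos, aq K3PO4, toluene, 60 °C
Reagents that add atoms: none
Why: Rhodium-catalysed asymmetric intramolecular 1,4-addition, a known route from boronate chalcones to 3-arylindan-1-ones: transmetalation gives an arylrhodium species of monovalent rhodium that adds to the β-carbon of the tethered enone, and the rhodium enolate is protonated. The new centre C3 is set by the chiral phosphoramidite, since the hub centres are too remote to interfere. Because the hub is chiral, any minor C3 epimer is a diastereomer and can be removed by chromatography.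

Step 10
Reactants: 12 indanone
Product: 13 (3S)-6-(benzyloxy)-3-(6-bromo-hub-8-yl)indan-1-one
Conditions: NBS, CH2Cl2, 0 °C
Reagents that add atoms: N-bromosuccinimide, O=C1CCC(=O)N1Br
Why: Electrophilic aromatic bromination at C6, the only free position of the phloroglucinol-type ring; the indanone ring is deactivated by its carbonyl group and the catechol ether rings are far less nucleophilic.

Step 11
Reactants: 13 (3S)-6-(benzyloxy)-3-(6-bromo-hub-8-yl)indan-1-one
Product: 14 (4S)-7-(benzyloxy)-4-(6-bromo-hub-8-yl)chroman-2-one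
Conditions: mCPBA, NaHCO3, CH2Cl2, 0 °C to rt
Reagents that add atoms: 3-chloroperoxybenzoic acid, OOC(=O)c1cccc(Cl)c1
Why: The peracid adds to the indanone carbonyl to give the tetrahedral Criegee adduct; the aromatic carbon C7a then shifts from carbon to the proximal peroxide oxygen as 3-chlorobenzoate leaves, so that oxygen ends up between C7a and the carbonyl carbon, which are the O1–C8a and O1–C2 bonds of unit 4. The closest known reaction type is the Baeyer–Villiger oxidation of indan-1-ones, 3-aryl ones included, to 3,4-dihydrocoumarins. The six-membered ring arises by one-atom expansion of the five-membered ketone through a 1,2-shift, not by cyclisation of an open chain, so no Baldwin-type closure is involved. No stereocentre is created; the migrating carbon is sp2, and the existing centre (C3 of 13, C4 of 14) is β to the carbonyl on the non-migrating side, cannot enolise and is retained. The selectivity needed is aryl over methylene migration; the aryl carbon bears positive charge in the transition state better than a primary alkyl carbon, as in the parent indanone, and the benzyloxy group, being meta to the migrating carbon, neither helps nor blocks. Chemoselectivity for the ketone over the electron-rich arenes rests on the bicarbonate buffer, on the absence of any free position on the brominated hub ring, and on the lower nucleophilicity of the benzylated catechol rings.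

Step 12
Reactants: 15 4-bromocatechol
Product: 16 4-bromo-1,2-bis(benzyloxy)benzene
Conditions: BnBr, K2CO3, DMF, rt
Reagents that add atoms: benzyl bromide, BrCc1ccccc1
Why: Williamson etherification of both phenols.

Step 13
Reactants: 16 4-bromo-1,2-bis(benzyloxy)benzene
Product: 17 3,4-bis(benzyloxy)phenylmagnesium bromide (titrated THF stock solution)
Conditions: Mg turnings, I2 (cat.), THF, rt to 40 °C; titration; kept under Ar
Reagents that add atoms: magnesium, [Mg]
Why: Grignard formation by insertion of magnesium into the aryl C–Br bond; benzyl aryl ethers are inert to arylmagnesium halides, and the THF solution keeps its titre under argon, so one stock supplies ring B in steps 14, 23 and 31.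

Step 14
Reactants: 14 lactone; 17 3,4-bis(benzyloxy)phenylmagnesium bromide
Product: 19 (4S)-7-(benzyloxy)-2-[3,4-bis(benzyloxy)phenyl]-4-(6-bromo-hub-8-yl)-4H-chromene, via keto-phenol 18 (not isolated)
Conditions: 17 (1.1 equiv), THF, −78 °C to −30 °C; aq NH4Cl; then TsOH·H2O (cat.), 4 Å MS, toluene, rt
Reagents that add atoms: none
Why: Grignard addition to a six-membered aryl lactone at low temperature gives the magnesium hemiketalate, which should hold until the quench and then give 18 in equilibrium with its 2-arylchroman-2-ol form. Acid-catalysed dehydration of that hemiketal gives the cyclic enol ether. The arylmagnesium reagent does not exchange with the aryl bromide on hub C6, and C4 is not enolisable in any intermediate and is retained.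

Step 15
Reactants: 19 4H-chromene
Product: 21 Fis-(4α→8)-6-bromo-hub (dimer bromide), via C3-borane 20 (not isolated)
Conditions: BH3·SMe2, THF, 0 °C to rt; then aq NaOH, H2O2, 0 °C to rt
Reagents that add atoms: hydrogen peroxide, OO
Why: Hydroboration–oxidation of a 2-aryl cyclic enol ether, known for flav-2-enes and 1-aryl glycals: boron goes to C3, β to the ring oxygen and away from the benzylic C2. Borane approaches the face opposite the pseudo-axial C4 aryl group, syn addition places H on C2 and B on C3 on that face, and oxidation with retention gives the 2,3-trans-3,4-trans flavan-3-ol, (2R,3S,4S) in unit 4.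

Step 16
Reactants: 21 dimer bromide
Product: 23 Fis-(4α→8)-hub-6-carbaldehyde, via dilithiated dimer 22 (not isolated)
Conditions: n-BuLi (2.2 equiv), THF, −78 °C; DMF; H2O
Reagents that add atoms: N,N-dimethylformamide, CN(C)C=O
Why: The first equivalent deprotonates the hydroxyl and the second effects bromine–lithium exchange at C6; formylation of the aryllithium with DMF follows as in step 4.

Step 17
Reactants: 24 4'-chloro-3'-hydroxyacetophenone
Product: 25 1-[3-(benzyloxy)-4-chlorophenyl]ethanone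
Conditions: BnBr, K2CO3, acetone, reflux
Reagents that add atoms: benzyl bromide, BrCc1ccccc1
Why: Williamson etherification of the phenol.

Step 18
Reactants: 25 1-[3-(benzyloxy)-4-chlorophenyl]ethanone
Product: 26 1-[5-(benzyloxy)-2-bromo-4-chlorophenyl]ethanone
Conditions: NBS, MeCN, rt
Reagents that add atoms: N-bromosuccinimide, O=C1CCC(=O)N1Br
Why: Electrophilic aromatic bromination para to the benzyloxy group; the other position ortho to the ether lies between it and the acetyl group and is more hindered.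

Step 19
Reactants: 23 dimer aldehyde; 26 1-[5-(benzyloxy)-2-bromo-4-chlorophenyl]ethanone
Product: 27 (E)-1-[5-(benzyloxy)-2-bromo-4-chlorophenyl]-3-(dimer-6-yl)prop-2-en-1-one
Conditions: KOH, EtOH/THF, rt
Reagents that add atoms: none
Why: Claisen–Schmidt condensation as in step 7; the free secondary hydroxyl is inert to hydroxide.

Step 20
Reactants: 27 bromochalcone
Product: 28 (E)-1-[5-(benzyloxy)-4-chloro-2-(4,4,5,5-tetramethyl-1,3,2-dioxaborolan-2-yl)phenyl]-3-(dimer-6-yl)prop-2-en-1-one
Conditions: B2pin2, Pd(dppf)Cl2, KOAc, dioxane, 80 °C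
Reagents that add atoms: bis(pinacolato)diboron, CC1(C)OB(OC1(C)C)B1OC(C)(C)C(C)(C)O1
Why: Miyaura borylation; zerovalent palladium with this ligand inserts into the C–Br bond ortho to the carbonyl group and leaves the C–Cl bond untouched.

Step 21
Reactants: 28 boronate chalcone
Product: 29 (3S)-6-(benzyloxy)-5-chloro-3-(dimer-6-yl)indan-1-one
Conditions: [RhCl(C2H4)2]2, (S)-MonoPhos, aq K3PO4, toluene, 60 °C
Reagents that add atoms: none
Why: Rhodium-catalysed asymmetric intramolecular 1,4-addition as in step 9; the new centre is set by the same ligand in the same sense, and a minor epimer is a separable diastereomer.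

Step 22
Reactants: 29 indanone
Product: 30 (4S)-7-(benzyloxy)-6-chloro-4-(dimer-6-yl)chroman-2-one
Conditions: mCPBA, NaHCO3, CH2Cl2, 0 °C to rt
Reagents that add atoms: 3-chloroperoxybenzoic acid, OOC(=O)c1cccc(Cl)c1
Why: Baeyer–Villiger ring expansion with aryl migration as in step 11. The hub ring is now fully substituted by carbon, and the buffered peracid should leave the free alcohol and the resorcinol-type ring of unit 4 alone.

Step 23
Reactants: 30 lactone; 17 3,4-bis(benzyloxy)phenylmagnesium bromide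
Product: 32 (4S)-7-(benzyloxy)-2-[3,4-bis(benzyloxy)phenyl]-6-chloro-4-(dimer-6-yl)-4H-chromene, via keto-phenol 31 (not isolated)
Conditions: 17 (2.2 equiv), THF, −78 °C to −30 °C; aq NH4Cl; then TsOH·H2O (cat.), 4 Å MS, toluene, rt
Reagents that add atoms: none
Why: Grignard addition to the lactone and acid-catalysed cyclodehydration as in step 14; one extra equivalent of 17 is consumed by the free hydroxyl, and the aryl chloride is inert to the arylmagnesium reagent.

Step 24
Reactants: 32 4H-chromene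
Product: 34 6-chloro-Fis-(4α→6)-[Fis-(4α→8)]-hub (trimer chloride), via C3-borane 33 (not isolated)
Conditions: BH3·SMe2 (excess), THF, 0 °C to rt; then aq NaOH, H2O2, 0 °C to rt
Reagents that add atoms: hydrogen peroxide, OO
Why: Hydroboration–oxidation as in step 15; addition anti to the C4 aryl group (here hub C6) gives the 2,3-trans-3,4-trans triad of unit 2.

Step 25
Reactants: 34 trimer chloride
Product: 35 6-vinyl-Fis-(4α→6)-[Fis-(4α→8)]-hub
Conditions: 4,4,5,5-tetramethyl-2-vinyl-1,3,2-dioxaborolane, Pd(OAc)2, SPhos, K3PO4, dioxane/H2O, 90 °C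
Reagents that add atoms: 4,4,5,5-tetramethyl-2-vinyl-1,3,2-dioxaborolane, C=CB1OC(C)(C)C(C)(C)O1
Why: Suzuki–Miyaura coupling; the dialkylbiarylphosphine lets zerovalent palladium insert into the electron-rich aryl chloride, which is the only carbon–halogen bond left.

Step 26
Reactants: 35 vinyl trimer
Product: 36 6-formyl-Fis-(4α→6)-[Fis-(4α→8)]-hub
Conditions: OsO4 (cat.), NaIO4, 2,6-lutidine, dioxane/H2O, rt
Reagents that add atoms: sodium periodate, [Na+].[O-]I(=O)(=O)=O
Why: Lemieux–Johnson oxidation: catalytic dihydroxylation of the only alkene followed by periodate cleavage; arenes, benzyl ethers and secondary alcohols are inert.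

Step 27
Reactants: 36 trimer aldehyde; 9 1-[5-(benzyloxy)-2-bromophenyl]ethanone
Product: 37 (E)-1-[5-(benzyloxy)-2-bromophenyl]-3-(trimer-6-yl)prop-2-en-1-one (enone on C6 of unit 2)
Conditions: KOH, EtOH/THF, rt
Reagents that add atoms: none
Why: Claisen–Schmidt condensation as in step 7; this aldehyde has only one ortho substituent and is less hindered than 6 or 23.

Step 28
Reactants: 37 bromochalcone
Product: 38 (E)-1-[5-(benzyloxy)-2-(4,4,5,5-tetramethyl-1,3,2-dioxaborolan-2-yl)phenyl]-3-(trimer-6-yl)prop-2-en-1-one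
Conditions: B2pin2, Pd(dppf)Cl2, KOAc, dioxane, 80 °C
Reagents that add atoms: bis(pinacolato)diboron, CC1(C)OB(OC1(C)C)B1OC(C)(C)C(C)(C)O1
Why: Miyaura borylation of the only aryl bromide, as in step 8.

Step 29
Reactants: 38 boronate chalcone
Product: 39 (3S)-6-(benzyloxy)-3-(trimer-6-yl)indan-1-one
Conditions: [RhCl(C2H4)2]2, (S)-MonoPhos, aq K3PO4, toluene, 60 °C
Reagents that add atoms: none
Why: Rhodium-catalysed asymmetric intramolecular 1,4-addition as in step 9, with the new centre set by the ligand; the β-aryl group has a single ortho substituent here, so insertion should be easier than in steps 9 and 21.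

Step 30
Reactants: 39 indanone
Product: 40 (4S)-7-(benzyloxy)-4-(trimer-6-yl)chroman-2-one
Conditions: mCPBA, NaHCO3, CH2Cl2, 0 °C to rt
Reagents that add atoms: 3-chloroperoxybenzoic acid, OOC(=O)c1cccc(Cl)c1
Why: Baeyer–Villiger ring expansion with aryl migration as in step 11; C4 of the new lactone is retained.

Step 31
Reactants: 40 lactone; 17 3,4-bis(benzyloxy)phenylmagnesium bromide
Product: 42 (4S)-7-(benzyloxy)-2-[3,4-bis(benzyloxy)phenyl]-4-(trimer-6-yl)-4H-chromene, via keto-phenol 41 (not isolated)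
Conditions: 17 (3.3 equiv), THF, −78 °C to −30 °C; aq NH4Cl; then TsOH·H2O (cat.), 4 Å MS, toluene, rt
Reagents that add atoms: none
Why: Grignard addition to the lactone and acid-catalysed cyclodehydration as in step 14; two equivalents of 17 serve as base for the two free hydroxyls.

Step 32
Reactants: 42 4H-chromene
Product: 44 Fis-(4α→6)-Fis-(4α→6)-[Fis-(4α→8)]-hub (tetradeca-O-benzyl tetramer), via C3-borane 43 (not isolated)
Conditions: BH3·SMe2 (excess), THF, 0 °C to rt; then aq NaOH, H2O2, 0 °C to rt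
Reagents that add atoms: hydrogen peroxide, OO
Why: Hydroboration–oxidation as in step 15; syn addition anti to the C4 aryl group completes the all-trans triad of unit 1.

Step 33
Reactants: 44 tetradeca-O-benzyl tetramer
Product: 45 fisetinidol-(4α→6)-fisetinidol-(4α→6)-[fisetinidol-(4α→8)]-catechin (CNP0263622.1)
Conditions: H2 (1 atm), Pd(OH)2/C, THF/MeOH/H2O, rt
Reagents that add atoms: none
Why: Hydrogenolysis of all fourteen benzyl ethers under neutral conditions, which spare the interflavan bonds and all stereocentres; the polyphenol is handled under inert gas.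

## Compound list

1 | (+)-catechin, (2R,3S)-2-(3,4-dihydroxyphenyl)chroman-3,5,7-triol | O[C@H]1Cc2c(O)cc(O)cc2O[C@@H]1c1ccc(O)c(O)c1 | starting material
2 | 5,7,3',4'-tetra-O-benzyl-(+)-catechin | c1c(OCc5ccccc5)c2c(cc1OCc5ccccc5)O[C@H](c1ccc(OCc5ccccc5)c(OCc5ccccc5)c1)[C@@H](O)C2 | intermediate
3 | 3,5,7,3',4'-penta-O-benzyl-(+)-catechin (hub) | c1c(OCc5ccccc5)c2c(cc1OCc5ccccc5)O[C@H](c1ccc(OCc5ccccc5)c(OCc5ccccc5)c1)[C@@H](OCc5ccccc5)C2 | intermediate
4 | 8-bromo-hub | c1c(OCc5ccccc5)c2c(c(Br)c1OCc5ccccc5)O[C@H](c1ccc(OCc5ccccc5)c(OCc5ccccc5)c1)[C@@H](OCc5ccccc5)C2 | intermediate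
5 | 8-lithio-hub | c1c(OCc5ccccc5)c2c(c([Li])c1OCc5ccccc5)O[C@H](c1ccc(OCc5ccccc5)c(OCc5ccccc5)c1)[C@@H](OCc5ccccc5)C2 | intermediate (not isolated)
6 | hub-8-carbaldehyde | c1c(OCc5ccccc5)c2c(c(C=O)c1OCc5ccccc5)O[C@H](c1ccc(OCc5ccccc5)c(OCc5ccccc5)c1)[C@@H](OCc5ccccc5)C2 | intermediate
7 | 3'-hydroxyacetophenone | CC(=O)c1cccc(O)c1 | starting material
8 | 3'-(benzyloxy)acetophenone | CC(=O)c1cccc(OCc2ccccc2)c1 | intermediate
9 | 1-[5-(benzyloxy)-2-bromophenyl]ethanone | CC(=O)c1cc(OCc2ccccc2)ccc1Br | intermediate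
10 | (E)-1-[5-(benzyloxy)-2-bromophenyl]-3-(hub-8-yl)prop-2-en-1-one | c1c(OCc5ccccc5)c2c(c(/C=C/C(=O)c3cc(OCc5ccccc5)ccc3Br)c1OCc5ccccc5)O[C@H](c1ccc(OCc5ccccc5)c(OCc5ccccc5)c1)[C@@H](OCc5ccccc5)C2 | intermediate
11 | (E)-1-[5-(benzyloxy)-2-(pinacolboryl)phenyl]-3-(hub-8-yl)prop-2-en-1-one | c1c(OCc5ccccc5)c2c(c(/C=C/C(=O)c3cc(OCc5ccccc5)ccc3B6OC(C)(C)C(C)(C)O6)c1OCc5ccccc5)O[C@H](c1ccc(OCc5ccccc5)c(OCc5ccccc5)c1)[C@@H](OCc5ccccc5)C2 | intermediate
12 | (3S)-6-(benzyloxy)-3-(hub-8-yl)indan-1-one | c1c(OCc5ccccc5)c2c(c([C@@H]3c4ccc(OCc5ccccc5)cc4C(=O)C3)c1OCc5ccccc5)O[C@H](c1ccc(OCc5ccccc5)c(OCc5ccccc5)c1)[C@@H](OCc5ccccc5)C2 | intermediate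
13 | (3S)-6-(benzyloxy)-3-(6-bromo-hub-8-yl)indan-1-one | Brc1c(OCc5ccccc5)c2c(c([C@@H]3c4ccc(OCc5ccccc5)cc4C(=O)C3)c1OCc5ccccc5)O[C@H](c1ccc(OCc5ccccc5)c(OCc5ccccc5)c1)[C@@H](OCc5ccccc5)C2 | intermediate
14 | (4S)-7-(benzyloxy)-4-(6-bromo-hub-8-yl)chroman-2-one | Brc1c(OCc5ccccc5)c2c(c([C@@H]3c4ccc(OCc5ccccc5)cc4OC(=O)C3)c1OCc5ccccc5)O[C@H](c1ccc(OCc5ccccc5)c(OCc5ccccc5)c1)[C@@H](OCc5ccccc5)C2 | intermediate
15 | 4-bromocatechol | Oc1ccc(Br)cc1O | starting material
16 | 4-bromo-1,2-bis(benzyloxy)benzene | Brc1ccc(OCc2ccccc2)c(OCc2ccccc2)c1 | intermediate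
17 | 3,4-bis(benzyloxy)phenylmagnesium bromide (titrated THF stock solution) | Br[Mg]c1ccc(OCc2ccccc2)c(OCc2ccccc2)c1 | intermediate
18 | (3S)-1-[3,4-bis(benzyloxy)phenyl]-3-[4-(benzyloxy)-2-hydroxyphenyl]-3-(6-bromo-hub-8-yl)propan-1-one (open form of the hemiketal) | Brc1c(OCc5ccccc5)c2c(c([C@@H](CC(=O)c3ccc(OCc5ccccc5)c(OCc5ccccc5)c3)c3ccc(OCc5ccccc5)cc3O)c1OCc5ccccc5)O[C@H](c1ccc(OCc5ccccc5)c(OCc5ccccc5)c1)[C@@H](OCc5ccccc5)C2 | intermediate (not isolated)
19 | (4S)-7-(benzyloxy)-2-[3,4-bis(benzyloxy)phenyl]-4-(6-bromo-hub-8-yl)-4H-chromene | Brc1c(OCc5ccccc5)c2c(c([C@@H]3c4ccc(OCc5ccccc5)cc4OC(c4ccc(OCc5ccccc5)c(OCc5ccccc5)c4)=C3)c1OCc5ccccc5)O[C@H](c1ccc(OCc5ccccc5)c(OCc5ccccc5)c1)[C@@H](OCc5ccccc5)C2 | intermediate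
20 | C3-borane from 19 (2,3-trans-3,4-trans, drawn as RBH2) | Brc1c(OCc5ccccc5)c2c(c([C@@H]3c4ccc(OCc5ccccc5)cc4O[C@H](c4ccc(OCc5ccccc5)c(OCc5ccccc5)c4)[C@H]3B)c1OCc5ccccc5)O[C@H](c1ccc(OCc5ccccc5)c(OCc5ccccc5)c1)[C@@H](OCc5ccccc5)C2 | intermediate (not isolated)
21 | Fis-(4α→8)-6-bromo-hub (dimer bromide; unit 4 is 2R,3S,4S) | Brc1c(OCc5ccccc5)c2c(c([C@@H]3c4ccc(OCc5ccccc5)cc4O[C@H](c4ccc(OCc5ccccc5)c(OCc5ccccc5)c4)[C@H]3O)c1OCc5ccccc5)O[C@H](c1ccc(OCc5ccccc5)c(OCc5ccccc5)c1)[C@@H](OCc5ccccc5)C2 | intermediate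
22 | dilithiated dimer (lithium alkoxide at O3 of unit 4, lithium at hub C6) | [Li]c1c(OCc5ccccc5)c2c(c([C@@H]3c4ccc(OCc5ccccc5)cc4O[C@H](c4ccc(OCc5ccccc5)c(OCc5ccccc5)c4)[C@H]3O[Li])c1OCc5ccccc5)O[C@H](c1ccc(OCc5ccccc5)c(OCc5ccccc5)c1)[C@@H](OCc5ccccc5)C2 | intermediate (not isolated)
23 | Fis-(4α→8)-hub-6-carbaldehyde | O=Cc1c(OCc5ccccc5)c2c(c([C@@H]3c4ccc(OCc5ccccc5)cc4O[C@H](c4ccc(OCc5ccccc5)c(OCc5ccccc5)c4)[C@H]3O)c1OCc5ccccc5)O[C@H](c1ccc(OCc5ccccc5)c(OCc5ccccc5)c1)[C@@H](OCc5ccccc5)C2 | intermediate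
24 | 4'-chloro-3'-hydroxyacetophenone | CC(=O)c1ccc(Cl)c(O)c1 | starting material
25 | 1-[3-(benzyloxy)-4-chlorophenyl]ethanone | CC(=O)c1ccc(Cl)c(OCc2ccccc2)c1 | intermediate
26 | 1-[5-(benzyloxy)-2-bromo-4-chlorophenyl]ethanone | CC(=O)c1cc(OCc2ccccc2)c(Cl)cc1Br | intermediate
27 | (E)-1-[5-(benzyloxy)-2-bromo-4-chlorophenyl]-3-(dimer-6-yl)prop-2-en-1-one | Brc1cc(Cl)c(OCc5ccccc5)cc1C(=O)/C=C/c1c(OCc5ccccc5)c2c(c([C@@H]3c4ccc(OCc5ccccc5)cc4O[C@H](c4ccc(OCc5ccccc5)c(OCc5ccccc5)c4)[C@H]3O)c1OCc5ccccc5)O[C@H](c1ccc(OCc5ccccc5)c(OCc5ccccc5)c1)[C@@H](OCc5ccccc5)C2 | intermediate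
28 | (E)-1-[5-(benzyloxy)-4-chloro-2-(pinacolboryl)phenyl]-3-(dimer-6-yl)prop-2-en-1-one | CC1(C)OB(OC1(C)C)c1cc(Cl)c(OCc5ccccc5)cc1C(=O)/C=C/c1c(OCc5ccccc5)c2c(c([C@@H]3c4ccc(OCc5ccccc5)cc4O[C@H](c4ccc(OCc5ccccc5)c(OCc5ccccc5)c4)[C@H]3O)c1OCc5ccccc5)O[C@H](c1ccc(OCc5ccccc5)c(OCc5ccccc5)c1)[C@@H](OCc5ccccc5)C2 | intermediate
29 | (3S)-6-(benzyloxy)-5-chloro-3-(dimer-6-yl)indan-1-one | Clc1cc2c(cc1OCc5ccccc5)C(=O)C[C@@H]2c1c(OCc5ccccc5)c2c(c([C@@H]3c4ccc(OCc5ccccc5)cc4O[C@H](c4ccc(OCc5ccccc5)c(OCc5ccccc5)c4)[C@H]3O)c1OCc5ccccc5)O[C@H](c1ccc(OCc5ccccc5)c(OCc5ccccc5)c1)[C@@H](OCc5ccccc5)C2 | intermediate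
30 | (4S)-7-(benzyloxy)-6-chloro-4-(dimer-6-yl)chroman-2-one | Clc1cc2c(cc1OCc5ccccc5)OC(=O)C[C@@H]2c1c(OCc5ccccc5)c2c(c([C@@H]3c4ccc(OCc5ccccc5)cc4O[C@H](c4ccc(OCc5ccccc5)c(OCc5ccccc5)c4)[C@H]3O)c1OCc5ccccc5)O[C@H](c1ccc(OCc5ccccc5)c(OCc5ccccc5)c1)[C@@H](OCc5ccccc5)C2 | intermediate
31 | (3S)-1-[3,4-bis(benzyloxy)phenyl]-3-[4-(benzyloxy)-5-chloro-2-hydroxyphenyl]-3-(dimer-6-yl)propan-1-one (open form of the hemiketal) | Clc1cc(c(O)cc1OCc5ccccc5)[C@H](CC(=O)c3ccc(OCc5ccccc5)c(OCc5ccccc5)c3)c1c(OCc5ccccc5)c2c(c([C@@H]3c4ccc(OCc5ccccc5)cc4O[C@H](c4ccc(OCc5ccccc5)c(OCc5ccccc5)c4)[C@H]3O)c1OCc5ccccc5)O[C@H](c1ccc(OCc5ccccc5)c(OCc5ccccc5)c1)[C@@H](OCc5ccccc5)C2 | intermediate (not isolated)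
32 | (4S)-7-(benzyloxy)-2-[3,4-bis(benzyloxy)phenyl]-6-chloro-4-(dimer-6-yl)-4H-chromene | Clc1cc2c(cc1OCc5ccccc5)OC(c3ccc(OCc5ccccc5)c(OCc5ccccc5)c3)=C[C@@H]2c1c(OCc5ccccc5)c2c(c([C@@H]3c4ccc(OCc5ccccc5)cc4O[C@H](c4ccc(OCc5ccccc5)c(OCc5ccccc5)c4)[C@H]3O)c1OCc5ccccc5)O[C@H](c1ccc(OCc5ccccc5)c(OCc5ccccc5)c1)[C@@H](OCc5ccccc5)C2 | intermediate
33 | C3-borane from 32 (2,3-trans-3,4-trans, drawn as RBH2) | Clc1cc2c(cc1OCc5ccccc5)O[C@H](c1ccc(OCc5ccccc5)c(OCc5ccccc5)c1)[C@@H](B)[C@@H]2c1c(OCc5ccccc5)c2c(c([C@@H]3c4ccc(OCc5ccccc5)cc4O[C@H](c4ccc(OCc5ccccc5)c(OCc5ccccc5)c4)[C@H]3O)c1OCc5ccccc5)O[C@H](c1ccc(OCc5ccccc5)c(OCc5ccccc5)c1)[C@@H](OCc5ccccc5)C2 | intermediate (not isolated)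
34 | 6-chloro-Fis-(4α→6)-[Fis-(4α→8)]-hub (trimer chloride) | Clc1cc2c(cc1OCc5ccccc5)O[C@H](c1ccc(OCc5ccccc5)c(OCc5ccccc5)c1)[C@@H](O)[C@@H]2c1c(OCc5ccccc5)c2c(c([C@@H]3c4ccc(OCc5ccccc5)cc4O[C@H](c4ccc(OCc5ccccc5)c(OCc5ccccc5)c4)[C@H]3O)c1OCc5ccccc5)O[C@H](c1ccc(OCc5ccccc5)c(OCc5ccccc5)c1)[C@@H](OCc5ccccc5)C2 | intermediate
35 | 6-vinyl-Fis-(4α→6)-[Fis-(4α→8)]-hub | C=Cc1cc2c(cc1OCc5ccccc5)O[C@H](c1ccc(OCc5ccccc5)c(OCc5ccccc5)c1)[C@@H](O)[C@@H]2c1c(OCc5ccccc5)c2c(c([C@@H]3c4ccc(OCc5ccccc5)cc4O[C@H](c4ccc(OCc5ccccc5)c(OCc5ccccc5)c4)[C@H]3O)c1OCc5ccccc5)O[C@H](c1ccc(OCc5ccccc5)c(OCc5ccccc5)c1)[C@@H](OCc5ccccc5)C2 | intermediate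
36 | 6-formyl-Fis-(4α→6)-[Fis-(4α→8)]-hub | O=Cc1cc2c(cc1OCc5ccccc5)O[C@H](c1ccc(OCc5ccccc5)c(OCc5ccccc5)c1)[C@@H](O)[C@@H]2c1c(OCc5ccccc5)c2c(c([C@@H]3c4ccc(OCc5ccccc5)cc4O[C@H](c4ccc(OCc5ccccc5)c(OCc5ccccc5)c4)[C@H]3O)c1OCc5ccccc5)O[C@H](c1ccc(OCc5ccccc5)c(OCc5ccccc5)c1)[C@@H](OCc5ccccc5)C2 | intermediate
37 | (E)-1-[5-(benzyloxy)-2-bromophenyl]-3-(trimer-6-yl)prop-2-en-1-one | Brc1ccc(OCc5ccccc5)cc1C(=O)/C=C/c1cc2c(cc1OCc5ccccc5)O[C@H](c1ccc(OCc5ccccc5)c(OCc5ccccc5)c1)[C@@H](O)[C@@H]2c1c(OCc5ccccc5)c2c(c([C@@H]3c4ccc(OCc5ccccc5)cc4O[C@H](c4ccc(OCc5ccccc5)c(OCc5ccccc5)c4)[C@H]3O)c1OCc5ccccc5)O[C@H](c1ccc(OCc5ccccc5)c(OCc5ccccc5)c1)[C@@H](OCc5ccccc5)C2 | intermediate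
38 | (E)-1-[5-(benzyloxy)-2-(pinacolboryl)phenyl]-3-(trimer-6-yl)prop-2-en-1-one | CC1(C)OB(OC1(C)C)c1ccc(OCc5ccccc5)cc1C(=O)/C=C/c1cc2c(cc1OCc5ccccc5)O[C@H](c1ccc(OCc5ccccc5)c(OCc5ccccc5)c1)[C@@H](O)[C@@H]2c1c(OCc5ccccc5)c2c(c([C@@H]3c4ccc(OCc5ccccc5)cc4O[C@H](c4ccc(OCc5ccccc5)c(OCc5ccccc5)c4)[C@H]3O)c1OCc5ccccc5)O[C@H](c1ccc(OCc5ccccc5)c(OCc5ccccc5)c1)[C@@H](OCc5ccccc5)C2 | intermediate
39 | (3S)-6-(benzyloxy)-3-(trimer-6-yl)indan-1-one | c5ccccc5COc1ccc2c(c1)C(=O)C[C@@H]2c1cc2c(cc1OCc5ccccc5)O[C@H](c1ccc(OCc5ccccc5)c(OCc5ccccc5)c1)[C@@H](O)[C@@H]2c1c(OCc5ccccc5)c2c(c([C@@H]3c4ccc(OCc5ccccc5)cc4O[C@H](c4ccc(OCc5ccccc5)c(OCc5ccccc5)c4)[C@H]3O)c1OCc5ccccc5)O[C@H](c1ccc(OCc5ccccc5)c(OCc5ccccc5)c1)[C@@H](OCc5ccccc5)C2 | intermediate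
40 | (4S)-7-(benzyloxy)-4-(trimer-6-yl)chroman-2-one | c5ccccc5COc1ccc2c(c1)OC(=O)C[C@@H]2c1cc2c(cc1OCc5ccccc5)O[C@H](c1ccc(OCc5ccccc5)c(OCc5ccccc5)c1)[C@@H](O)[C@@H]2c1c(OCc5ccccc5)c2c(c([C@@H]3c4ccc(OCc5ccccc5)cc4O[C@H](c4ccc(OCc5ccccc5)c(OCc5ccccc5)c4)[C@H]3O)c1OCc5ccccc5)O[C@H](c1ccc(OCc5ccccc5)c(OCc5ccccc5)c1)[C@@H](OCc5ccccc5)C2 | intermediate
41 | (3S)-1-[3,4-bis(benzyloxy)phenyl]-3-[4-(benzyloxy)-2-hydroxyphenyl]-3-(trimer-6-yl)propan-1-one (open form of the hemiketal) | c5ccccc5COc1ccc(c(O)c1)[C@H](CC(=O)c3ccc(OCc5ccccc5)c(OCc5ccccc5)c3)c1cc2c(cc1OCc5ccccc5)O[C@H](c1ccc(OCc5ccccc5)c(OCc5ccccc5)c1)[C@@H](O)[C@@H]2c1c(OCc5ccccc5)c2c(c([C@@H]3c4ccc(OCc5ccccc5)cc4O[C@H](c4ccc(OCc5ccccc5)c(OCc5ccccc5)c4)[C@H]3O)c1OCc5ccccc5)O[C@H](c1ccc(OCc5ccccc5)c(OCc5ccccc5)c1)[C@@H](OCc5ccccc5)C2 | intermediate (not isolated)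
42 | (4S)-7-(benzyloxy)-2-[3,4-bis(benzyloxy)phenyl]-4-(trimer-6-yl)-4H-chromene | c5ccccc5COc1ccc2c(c1)OC(c3ccc(OCc5ccccc5)c(OCc5ccccc5)c3)=C[C@@H]2c1cc2c(cc1OCc5ccccc5)O[C@H](c1ccc(OCc5ccccc5)c(OCc5ccccc5)c1)[C@@H](O)[C@@H]2c1c(OCc5ccccc5)c2c(c([C@@H]3c4ccc(OCc5ccccc5)cc4O[C@H](c4ccc(OCc5ccccc5)c(OCc5ccccc5)c4)[C@H]3O)c1OCc5ccccc5)O[C@H](c1ccc(OCc5ccccc5)c(OCc5ccccc5)c1)[C@@H](OCc5ccccc5)C2 | intermediate
43 | C3-borane from 42 (2,3-trans-3,4-trans, drawn as RBH2) | c5ccccc5COc1ccc2c(c1)O[C@H](c1ccc(OCc5ccccc5)c(OCc5ccccc5)c1)[C@@H](B)[C@@H]2c1cc2c(cc1OCc5ccccc5)O[C@H](c1ccc(OCc5ccccc5)c(OCc5ccccc5)c1)[C@@H](O)[C@@H]2c1c(OCc5ccccc5)c2c(c([C@@H]3c4ccc(OCc5ccccc5)cc4O[C@H](c4ccc(OCc5ccccc5)c(OCc5ccccc5)c4)[C@H]3O)c1OCc5ccccc5)O[C@H](c1ccc(OCc5ccccc5)c(OCc5ccccc5)c1)[C@@H](OCc5ccccc5)C2 | intermediate (not isolated)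
44 | Fis-(4α→6)-Fis-(4α→6)-[Fis-(4α→8)]-hub (tetradeca-O-benzyl tetramer, three free 3-OH) | c5ccccc5COc1ccc2c(c1)O[C@H](c1ccc(OCc5ccccc5)c(OCc5ccccc5)c1)[C@@H](O)[C@@H]2c1cc2c(cc1OCc5ccccc5)O[C@H](c1ccc(OCc5ccccc5)c(OCc5ccccc5)c1)[C@@H](O)[C@@H]2c1c(OCc5ccccc5)c2c(c([C@@H]3c4ccc(OCc5ccccc5)cc4O[C@H](c4ccc(OCc5ccccc5)c(OCc5ccccc5)c4)[C@H]3O)c1OCc5ccccc5)O[C@H](c1ccc(OCc5ccccc5)c(OCc5ccccc5)c1)[C@@H](OCc5ccccc5)C2 | intermediate
45 | fisetinidol-(4α→6)-fisetinidol-(4α→6)-[fisetinidol-(4α→8)]-catechin (CNP0263622.1) | Oc1ccc2c(c1)O[C@H](c1ccc(O)c(O)c1)[C@@H](O)[C@@H]2c1cc2c(cc1O)O[C@H](c1ccc(O)c(O)c1)[C@@H](O)[C@@H]2c1c(O)c2c(c([C@@H]3c4ccc(O)cc4O[C@H](c4ccc(O)c(O)c4)[C@H]3O)c1O)O[C@H](c1ccc(O)c(O)c1)[C@@H](O)C2 | target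

## Step count and least certain steps

Total: 33 steps. Longest linear sequence: 27 steps from (+)-catechin (steps 1–4, 7–11, 14–16, 19–24, 25–33).

**Step 11 (key step; the same concern holds for steps 22 and 30).**
- What may go wrong: peracid addition to the conjugated aryl ketone may be slow under buffered conditions, so that oxidation of the electron-rich hub or catechol ether rings competes. Some methylene migration is also possible, more so in step 22, where chlorine sits para to the migrating carbon.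
- Fallback, from 6 back to 14 without oxygen insertion: Horner–Wadsworth–Emmons olefination of aldehyde 6 with triethyl phosphonoacetate gives ethyl (E)-3-(hub-8-yl)prop-2-enoate F1. Rhodium-catalysed asymmetric 1,4-addition of [4-(benzyloxy)-2-hydroxyphenyl]boronic acid F2, with [RhCl(C2H4)2]2 and a chiral diene, gives the phenolic ester ethyl (3S)-3-[4-(benzyloxy)-2-hydroxyphenyl]-3-(hub-8-yl)propanoate F3. Acid-catalysed lactonisation of the ortho-phenol onto the ester gives (4S)-7-(benzyloxy)-4-(hub-8-yl)chroman-2-one F4. Bromination with NBS at hub C6 returns to 14.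

**Step 9 (and steps 21 and 29).**
- What may go wrong: protodeboronation may outrun insertion of the hindered, electron-rich enone, and facial discrimination by the ligand may be poor next to the doubly ortho-substituted hub ring.
- Fallback, from 10 back to 12: palladium-catalysed asymmetric reductive Heck cyclisation of bromochalcone 10 (Pd(OAc)2, a chiral biaryl bisphosphine, a trialkylamine as hydride source) closes the same bond without any boron intermediate. This detour makes no compound outside the list (F0).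

**Step 14 (and steps 23 and 31).**
- What may go wrong: the magnesium hemiketalate may open to the ketone phenoxide before the quench, so that a second equivalent of 17 adds; the basic reagent may enolise the lactone and leave it unchanged; or acid may induce hydride transfer between molecules of the 4H-chromene during the dehydration.
- Fallback, from 14 back to 19 through 18: the lactone is opened with N,O-dimethylhydroxylamine hydrochloride and AlMe3 to the phenolic Weinreb amide (3S)-3-[4-(benzyloxy)-2-hydroxyphenyl]-3-(6-bromo-hub-8-yl)-N-methoxy-N-methylpropanamide F5. Grignard reagent 17 (two equivalents, the first taken up by the phenol) then adds once, because the chelated tetrahedral intermediate holds until work-up. This gives keto-phenol 18, which is dehydrated to 19 as before.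

**Step 15 (and steps 24 and 32).**
- What may go wrong: hydroboration of the hindered trisubstituted enol ether may be slow, with erosion of facial selectivity or β-elimination of the alkoxy group from the C3 borane.
- Fallback, from 14 back to 21: the potassium enolate of lactone 14 (KN(SiMe3)2, −78 °C) is hydroxylated by 2-(phenylsulfonyl)-3-phenyloxaziridine on the face away from the C4 aryl group, giving the trans-3-hydroxy lactone F6. Addition of excess Grignard reagent 17 gives the hemiketal F7. Reduction with Et3SiH and BF3·OEt2 through the oxocarbenium ion, with axial hydride delivery, gives the 2,3-trans flavan-3-ol 21.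

**Step 16.**
- What may go wrong: the hindered aryllithium may be protonated, or the flanking benzyl ethers may undergo anionic rearrangement before DMF is trapped; the lithium alkoxide may also cause aggregation.
- Fallback, from 21 back to 23: Suzuki–Miyaura vinylation of bromide 21 (Pd(OAc)2, SPhos, 4,4,5,5-tetramethyl-2-vinyl-1,3,2-dioxaborolane) gives 6-vinyl-Fis-(4α→8)-hub F8, and Lemieux–Johnson cleavage (OsO4 cat., NaIO4) gives aldehyde 23, as in steps 25 and 26.

## Further compounds

F1 | step 11 | ethyl (E)-3-(hub-8-yl)prop-2-enoate | c1c(OCc5ccccc5)c2c(c(/C=C/C(=O)OCC)c1OCc5ccccc5)O[C@H](c1ccc(OCc5ccccc5)c(OCc5ccccc5)c1)[C@@H](OCc5ccccc5)C2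
F2 | step 11 | [4-(benzyloxy)-2-hydroxyphenyl]boronic acid | OB(O)c1ccc(OCc2ccccc2)cc1O
F3 | step 11 | ethyl (3S)-3-[4-(benzyloxy)-2-hydroxyphenyl]-3-(hub-8-yl)propanoate | c1c(OCc5ccccc5)c2c(c([C@@H](CC(=O)OCC)c3ccc(OCc5ccccc5)cc3O)c1OCc5ccccc5)O[C@H](c1ccc(OCc5ccccc5)c(OCc5ccccc5)c1)[C@@H](OCc5ccccc5)C2
F4 | step 11 | (4S)-7-(benzyloxy)-4-(hub-8-yl)chroman-2-one | c1c(OCc5ccccc5)c2c(c([C@@H]3c4ccc(OCc5ccccc5)cc4OC(=O)C3)c1OCc5ccccc5)O[C@H](c1ccc(OCc5ccccc5)c(OCc5ccccc5)c1)[C@@H](OCc5ccccc5)C2
F0 | step 9 | none | none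
F5 | step 14 | (3S)-3-[4-(benzyloxy)-2-hydroxyphenyl]-3-(6-bromo-hub-8-yl)-N-methoxy-N-methylpropanamide | Brc1c(OCc5ccccc5)c2c(c([C@@H](CC(=O)N(C)OC)c3ccc(OCc5ccccc5)cc3O)c1OCc5ccccc5)O[C@H](c1ccc(OCc5ccccc5)c(OCc5ccccc5)c1)[C@@H](OCc5ccccc5)C2
F6 | step 15 | 7-(benzyloxy)-4-(6-bromo-hub-8-yl)-3-hydroxychroman-2-one (3,4-trans) | Brc1c(OCc5ccccc5)c2c(c([C@@H]3c4ccc(OCc5ccccc5)cc4OC(=O)[C@H]3O)c1OCc5ccccc5)O[C@H](c1ccc(OCc5ccccc5)c(OCc5ccccc5)c1)[C@@H](OCc5ccccc5)C2
F7 | step 15 | 7-(benzyloxy)-2-[3,4-bis(benzyloxy)phenyl]-4-(6-bromo-hub-8-yl)chroman-2,3-diol (hemiketal, 3,4-trans, both C2 epimers) | Brc1c(OCc5ccccc5)c2c(c([C@@H]3c4ccc(OCc5ccccc5)cc4OC(O)(c4ccc(OCc5ccccc5)c(OCc5ccccc5)c4)[C@H]3O)c1OCc5ccccc5)O[C@H](c1ccc(OCc5ccccc5)c(OCc5ccccc5)c1)[C@@H](OCc5ccccc5)C2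
F8 | step 16 | 6-vinyl-Fis-(4α→8)-hub | C=Cc1c(OCc5ccccc5)c2c(c([C@@H]3c4ccc(OCc5ccccc5)cc4O[C@H](c4ccc(OCc5ccccc5)c(OCc5ccccc5)c4)[C@H]3O)c1OCc5ccccc5)O[C@H](c1ccc(OCc5ccccc5)c(OCc5ccccc5)c1)[C@@H](OCc5ccccc5)C2
A1 | alternative 1 | protected tetramer with triisopropylsilyl ethers on hub O5 and O7 | c5ccccc5COc1ccc2c(c1)O[C@H](c1ccc(OCc5ccccc5)c(OCc5ccccc5)c1)[C@@H](OCc5ccccc5)[C@@H]2c1cc2c(cc1OCc5ccccc5)O[C@H](c1ccc(OCc5ccccc5)c(OCc5ccccc5)c1)[C@@H](OCc5ccccc5)[C@@H]2c1c(O[Si](C(C)C)(C(C)C)C(C)C)c2c(c([C@@H]3c4ccc(OCc5ccccc5)cc4O[C@H](c4ccc(OCc5ccccc5)c(OCc5ccccc5)c4)[C@H]3OCc5ccccc5)c1O[Si](C(C)C)(C(C)C)C(C)C)O[C@H](c1ccc(OCc5ccccc5)c(OCc5ccccc5)c1)[C@@H](OCc5ccccc5)C2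
A2 | alternative 2 | tris(flav-3-ene) tetramer | c5ccccc5COc1ccc2c(c1)O[C@H](c1ccc(OCc5ccccc5)c(OCc5ccccc5)c1)C=C2c1cc2c(cc1OCc5ccccc5)O[C@H](c1ccc(OCc5ccccc5)c(OCc5ccccc5)c1)C=C2c1c(OCc5ccccc5)c2c(c(C3=C[C@@H](c4ccc(OCc5ccccc5)c(OCc5ccccc5)c4)Oc4cc(OCc5ccccc5)ccc34)c1OCc5ccccc5)O[C@H](c1ccc(OCc5ccccc5)c(OCc5ccccc5)c1)[C@@H](OCc5ccccc5)C2
A3 | alternative 3 | unit 1 bonded to C6 of a 7-siloxy-8a-hydroxy ring A for unit 2 | c5ccccc5COc1ccc2c(c1)O[C@H](c1ccc(OCc5ccccc5)c(OCc5ccccc5)c1)[C@@H](OCc5ccccc5)[C@@H]2c1ccc(O)cc1O[Si](C(C)C)(C(C)C)C(C)C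
A4 | alternative 3 | (triisopropylsiloxy)acetylene | C#CO[Si](C(C)C)(C(C)C)C(C)C
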